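**Plan** (prostanoid numbering: C1 carboxyl, ring C8–C12, enone C13=C14–C15=O)

- Retrosynthesis: cut C13=C14 first (Horner–Wadsworth–Emmons; the 15-keto enone is the direct olefination product, so C15 needs no redox step), then C5=C6 (Z-selective Wittig on a lactol), then the ring bonds C8–C12 and C10–C11.
- Enabling feature: in the cyclopentane C8–C12, C12 is α to C13 (an aldehyde carbon before olefination), and C8 is β to the C6 carboxyl carbon and α to C9 (a ketone before reduction). The ring bond C8–C12 is therefore the bond of an enamine Michael addition onto a γ-keto enoate.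
- Forward: the ring arises first, in one amine-catalysed domino Michael/Michael reaction (formal (3+2) cycloaddition) of a 3-silylacrolein (C11–C13, silicon as masked 11-OH) with ethyl 4-oxopent-2-enoate (C6–C10). The second Michael addition closes the ring at C8–C12.
- Then: reduction and lactonisation, Fleming–Tamao oxidation, α-chain by Wittig reaction, ω-chain enone by Horner–Wadsworth–Emmons olefination last, one desilylation.
- Stereochemistry: C11 and C12 from the chiral amine catalyst; C8 from the ring closure (all-trans); C9 from hydride attack anti to the C8 substituent; C11–O by retentive C–Si oxidation; 5Z from the non-stabilised ylide; 13E from the stabilised phosphonate.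

Key step: step 3

Remark: the sense of induction in step 3 is assigned from the usual steric model of diarylprolinol silyl ethers (attack anti to the CPh2OSiMe3 group on the E-iminium ion and on the E-enamine), which calls for the (R)-catalyst.

**Route**

Step 1
Reactants: 1 prop-2-yn-1-ol; 2 dimethyl(phenyl)silane
Product: 3 (E)-3-[dimethyl(phenyl)silyl]prop-2-en-1-ol
Conditions: PtCl2 (cat.), XPhos, THF, 50 °C
Reagents that add atoms: none
Why: Platinum-catalysed syn-hydrosilylation of the terminal alkyne, steered to the distal carbon by the propargylic hydroxyl and the bulky phosphine, should give the (E)-β-vinylsilane; no stereocenter is formed.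

Step 2
Reactants: 3 (E)-3-[dimethyl(phenyl)silyl]prop-2-en-1-ol
Product: 4 (E)-3-[dimethyl(phenyl)silyl]prop-2-enal
Conditions: MnO2, CH2Cl2, rt
Reagents that add atoms: none
Why: Allylic oxidation with MnO2 should stop at the enal and leave the vinylsilane and the E geometry untouched.

Step 3
Reactants: 4 (E)-3-[dimethyl(phenyl)silyl]prop-2-enal; 5 ethyl (E)-4-oxopent-2-enoate
Product: 7 ethyl 2-[(1R,2S,3R)-3-[dimethyl(phenyl)silyl]-2-formyl-5-oxocyclopentyl]acetate, via open-chain enamine adduct 6 (not isolated)
Conditions: (R)-α,α-diphenylprolinol trimethylsilyl ether (10 mol %), 4-nitrophenol, i-PrOH, rt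
Reagents that add atoms: none
Why: The secondary amine converts enal 4 into an E-iminium ion, the enol of the methyl ketone of 5 adds to its β-carbon (first Michael addition), and the enamine 6 so formed attacks, within the same molecule, the enoate carbon that is β to the ester and α to the ketone (second Michael addition), which closes the cyclopentanone between the formyl-bearing and the acetate-bearing carbons before hydrolysis returns the catalyst. The closest known reaction type is the diarylprolinol silyl ether-catalysed domino Michael/Michael reaction (formal (3+2) cycloaddition) of β-substituted enals with γ-keto enoates, together with enamine-catalysed intramolecular Michael cyclisations of formyl enones. The one ring that closes is the five-membered carbocycle, in a 5-exo-trig (enolexo) closure. The silyl-bearing center is set by the catalyst, because the nucleophile enters the iminium ion on the face anti to the CPh2OSiMe3 group; the formyl-bearing center is set in the ring closure, where the E-enamine reacts on the same unshielded face and so places CHO trans to silicon; the acetate-bearing center follows from the cyclisation transition state that keeps the enoate chain away from the enamine, and being α to the ketone it can also settle by enolisation in this all-trans, most stable arrangement. The step needs attack at the carbon α to the ketone (5-exo) instead of the carbon β to it (6-endo), and the methyl group as the only donor: the tether length secures the first, the fact that the methyl group is the only enolisable position of 5 secures the second, and 4-nitrophenol speeds enolisation and catalyst turnover.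

Step 4
Reactants: 7 ethyl 2-[(1R,2S,3R)-3-[dimethyl(phenyl)silyl]-2-formyl-5-oxocyclopentyl]acetate
Product: 9 (3aR,4S,5R,6aS)-5-[dimethyl(phenyl)silyl]-4-(hydroxymethyl)hexahydro-2H-cyclopenta[b]furan-2-one, via diol ester 8 (not isolated)
Conditions: LiAlH(O-t-Bu)3, THF, 60 °C; then aq. HCl, rt
Reagents that add atoms: none
Why: The hindered hydride should reduce aldehyde and ketone but not the ester, and should attack the ring ketone anti to the adjacent CH2CO2Et group, so that the new carbinol is cis to that group and lactonises on acidification (substrate-controlled reduction, then lactonisation).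

Step 5
Reactants: 9 (3aR,4S,5R,6aS)-5-[dimethyl(phenyl)silyl]-4-(hydroxymethyl)hexahydro-2H-cyclopenta[b]furan-2-one
Product: 11 (3aR,4S,5R,6aS)-5-hydroxy-4-(hydroxymethyl)hexahydro-2H-cyclopenta[b]furan-2-one, via fluorosilane 10 (not isolated)
Conditions: HBF4·OEt2, CH2Cl2, rt; then KF, KHCO3, 30% aq. H2O2, THF/MeOH, rt; acidic work-up
Reagents that add atoms: hydrogen peroxide, OO
Why: Fleming–Tamao oxidation: protodesilylation of the phenyl group gives the fluorosilane, and the peroxide-induced shift of carbon from silicon to oxygen proceeds with retention, so the silyl-bearing center should become the carbinol center of the same configuration.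

Step 6
Reactants: 11 (3aR,4S,5R,6aS)-5-hydroxy-4-(hydroxymethyl)hexahydro-2H-cyclopenta[b]furan-2-one
Product: 12 (3aR,4S,5R,6aS)-5-(tert-butyldimethylsilyloxy)-4-[(tert-butyldimethylsilyloxy)methyl]hexahydro-2H-cyclopenta[b]furan-2-one
Conditions: TBSCl (2.5 equiv), imidazole, DMF, rt
Reagents that add atoms: tert-butyl(chloro)dimethylsilane, CC(C)(C)[Si](C)(C)Cl
Why: Standard silyl ether formation at the primary and the secondary hydroxyl; no stereocenter is touched.

Step 7
Reactants: 12 (3aR,4S,5R,6aS)-5-(tert-butyldimethylsilyloxy)-4-[(tert-butyldimethylsilyloxy)methyl]hexahydro-2H-cyclopenta[b]furan-2-one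
Product: 13 (3aR,4S,5R,6aS)-5-(tert-butyldimethylsilyloxy)-4-[(tert-butyldimethylsilyloxy)methyl]hexahydro-2H-cyclopenta[b]furan-2-ol (anomer mixture)
Conditions: i-Bu2AlH, CH2Cl2, −78 °C; aq. potassium sodium tartrate work-up
Reagents that add atoms: none
Why: Partial reduction of the γ-lactone to the lactol; the tetrahedral aluminate is stable at −78 °C, which should prevent over-reduction, and the silyl ethers are inert.

Step 8
Reactants: 13 (3aR,4S,5R,6aS)-5-(tert-butyldimethylsilyloxy)-4-[(tert-butyldimethylsilyloxy)methyl]hexahydro-2H-cyclopenta[b]furan-2-ol; 14 (4-carboxybutyl)triphenylphosphonium bromide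
Product: 15 (Z)-7-[(1R,2S,3R,5S)-3-(tert-butyldimethylsilyloxy)-2-[(tert-butyldimethylsilyloxy)methyl]-5-hydroxycyclopentyl]hept-5-enoic acid
Conditions: 14, KOt-Bu, THF, 0 °C; then 13, −20 to 0 °C; aq. citric acid work-up
Reagents that add atoms: none
Why: Wittig olefination of the open-chain aldehyde form of the lactol with the non-stabilised ylide should give the Z-alkene under kinetic control; the low temperature is chosen to hold back silyl migration from O11 to the new C9 alkoxide.

Step 9
Reactants: 15 (Z)-7-[(1R,2S,3R,5S)-3-(tert-butyldimethylsilyloxy)-2-[(tert-butyldimethylsilyloxy)methyl]-5-hydroxycyclopentyl]hept-5-enoic acid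
Product: 16 (Z)-7-[(1R,2S,3R,5S)-3-(tert-butyldimethylsilyloxy)-5-hydroxy-2-(hydroxymethyl)cyclopentyl]hept-5-enoic acid
Conditions: HF·pyridine, pyridine, THF, 0 °C
Reagents that add atoms: none
Why: Selective desilylation: the unhindered primary silyl ether should be cleaved much faster by buffered HF than the secondary one on the ring.

Step 10
Reactants: 16 (Z)-7-[(1R,2S,3R,5S)-3-(tert-butyldimethylsilyloxy)-5-hydroxy-2-(hydroxymethyl)cyclopentyl]hept-5-enoic acid
Product: 17 (Z)-7-[(1R,2R,3R,5S)-3-(tert-butyldimethylsilyloxy)-2-formyl-5-hydroxycyclopentyl]hept-5-enoic acid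
Conditions: TEMPO (cat.), PhI(OAc)2, dry CH2Cl2, rt
Reagents that add atoms: none
Why: Oxoammonium (TEMPO) oxidation is selective for primary over secondary alcohols and stops at the aldehyde without water, and its near-neutral medium should spare the α-stereocenter and the β-silyloxy group; the C9 hydroxyl is trans to the formyl group and cannot form a lactol.

Step 11
Reactants: 17 (Z)-7-[(1R,2R,3R,5S)-3-(tert-butyldimethylsilyloxy)-2-formyl-5-hydroxycyclopentyl]hept-5-enoic acid; 18 dimethyl (2-oxoheptyl)phosphonate
Product: 19 (Z)-7-[(1R,2R,3R,5S)-3-(tert-butyldimethylsilyloxy)-5-hydroxy-2-[(E)-3-oxooct-1-enyl]cyclopentyl]hept-5-enoic acid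
Conditions: 18, LiCl, i-Pr2NEt (excess), MeCN, rt
Reagents that add atoms: none
Why: Horner–Wadsworth–Emmons olefination with the stabilised β-keto phosphonate should give the E-enone, and the mild LiCl/amine conditions should avoid epimerisation and β-elimination while the carboxylic acid rides along as its ammonium salt.

Step 12
Reactants: 19 (Z)-7-[(1R,2R,3R,5S)-3-(tert-butyldimethylsilyloxy)-5-hydroxy-2-[(E)-3-oxooct-1-enyl]cyclopentyl]hept-5-enoic acid
Product: 20 15-keto-PGF2alpha, (Z)-7-[(1R,2R,3R,5S)-3,5-dihydroxy-2-[(E)-3-oxooct-1-enyl]cyclopentyl]hept-5-enoic acid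
Conditions: HF·pyridine, MeCN, 0 °C to rt
Reagents that add atoms: none
Why: Desilylation of the remaining secondary silyl ether under mildly acidic fluoride conditions, which the enone, the Z-alkene and the free acid should tolerate; no stereocenter is touched.

**Compound list**

1 | prop-2-yn-1-ol | C#CCO | starting material
2 | dimethyl(phenyl)silane | C[SiH](C)c1ccccc1 | starting material
3 | (E)-3-[dimethyl(phenyl)silyl]prop-2-en-1-ol | OC/C=C/[Si](C)(C)c1ccccc1 | intermediate
4 | (E)-3-[dimethyl(phenyl)silyl]prop-2-enal | O=C/C=C/[Si](C)(C)c1ccccc1 | intermediate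
5 | ethyl (E)-4-oxopent-2-enoate | CCOC(=O)/C=C/C(C)=O | starting material
6 | ethyl (2E,6R,7E)-6-[dimethyl(phenyl)silyl]-8-[(2R)-2-[diphenyl(trimethylsilyloxy)methyl]pyrrolidin-1-yl]-4-oxoocta-2,7-dienoate (catalyst-bound enamine of the open-chain Michael adduct) | CCOC(=O)/C=C/C(=O)C[C@@H]([Si](C)(C)c1ccccc1)/C=C/N1CCC[C@@H]1C(c1ccccc1)(c1ccccc1)O[Si](C)(C)C | intermediate (not isolated)
7 | ethyl 2-[(1R,2S,3R)-3-[dimethyl(phenyl)silyl]-2-formyl-5-oxocyclopentyl]acetate | O=C[C@@H]1[C@@H](CC(=O)OCC)C(=O)C[C@H]1[Si](C)(C)c1ccccc1 | intermediate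
8 | ethyl 2-[(1R,2S,3R,5S)-3-[dimethyl(phenyl)silyl]-5-hydroxy-2-(hydroxymethyl)cyclopentyl]acetate | OC[C@@H]1[C@@H](CC(=O)OCC)[C@@H](O)C[C@H]1[Si](C)(C)c1ccccc1 | intermediate (not isolated)
9 | (3aR,4S,5R,6aS)-5-[dimethyl(phenyl)silyl]-4-(hydroxymethyl)hexahydro-2H-cyclopenta[b]furan-2-one | OC[C@@H]1[C@@H](CC(=O)O2)[C@@H]2C[C@H]1[Si](C)(C)c1ccccc1 | intermediate
10 | (3aR,4S,5R,6aS)-5-[fluoro(dimethyl)silyl]-4-(hydroxymethyl)hexahydro-2H-cyclopenta[b]furan-2-one | OC[C@@H]1[C@@H](CC(=O)O2)[C@@H]2C[C@H]1[Si](C)(C)F | intermediate (not isolated)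
11 | (3aR,4S,5R,6aS)-5-hydroxy-4-(hydroxymethyl)hexahydro-2H-cyclopenta[b]furan-2-one | OC[C@@H]1[C@@H](CC(=O)O2)[C@@H]2C[C@H]1O | intermediate
12 | (3aR,4S,5R,6aS)-5-(tert-butyldimethylsilyloxy)-4-[(tert-butyldimethylsilyloxy)methyl]hexahydro-2H-cyclopenta[b]furan-2-one | CC(C)(C)[Si](C)(C)OC[C@@H]1[C@@H](CC(=O)O2)[C@@H]2C[C@H]1O[Si](C)(C)C(C)(C)C | intermediate
13 | (3aR,4S,5R,6aS)-5-(tert-butyldimethylsilyloxy)-4-[(tert-butyldimethylsilyloxy)methyl]hexahydro-2H-cyclopenta[b]furan-2-ol (anomer mixture) | CC(C)(C)[Si](C)(C)OC[C@@H]1[C@@H](CC(O)O2)[C@@H]2C[C@H]1O[Si](C)(C)C(C)(C)C | intermediate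
14 | (4-carboxybutyl)triphenylphosphonium bromide | OC(=O)CCCC[P+](c1ccccc1)(c1ccccc1)c1ccccc1.[Br-] | starting material
15 | (Z)-7-[(1R,2S,3R,5S)-3-(tert-butyldimethylsilyloxy)-2-[(tert-butyldimethylsilyloxy)methyl]-5-hydroxycyclopentyl]hept-5-enoic acid | CC(C)(C)[Si](C)(C)OC[C@@H]1[C@@H](C/C=C\CCCC(=O)O)[C@@H](O)C[C@H]1O[Si](C)(C)C(C)(C)C | intermediate
16 | (Z)-7-[(1R,2S,3R,5S)-3-(tert-butyldimethylsilyloxy)-5-hydroxy-2-(hydroxymethyl)cyclopentyl]hept-5-enoic acid | OC[C@@H]1[C@@H](C/C=C\CCCC(=O)O)[C@@H](O)C[C@H]1O[Si](C)(C)C(C)(C)C | intermediate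
17 | (Z)-7-[(1R,2R,3R,5S)-3-(tert-butyldimethylsilyloxy)-2-formyl-5-hydroxycyclopentyl]hept-5-enoic acid | O=C[C@@H]1[C@@H](C/C=C\CCCC(=O)O)[C@@H](O)C[C@H]1O[Si](C)(C)C(C)(C)C | intermediate
18 | dimethyl (2-oxoheptyl)phosphonate | CCCCCC(=O)CP(=O)(OC)OC | starting material
19 | (Z)-7-[(1R,2R,3R,5S)-3-(tert-butyldimethylsilyloxy)-5-hydroxy-2-[(E)-3-oxooct-1-enyl]cyclopentyl]hept-5-enoic acid | CCCCCC(=O)/C=C/[C@@H]1[C@@H](C/C=C\CCCC(=O)O)[C@@H](O)C[C@H]1O[Si](C)(C)C(C)(C)C | intermediate
20 | 15-keto-PGF2alpha, (Z)-7-[(1R,2R,3R,5S)-3,5-dihydroxy-2-[(E)-3-oxooct-1-enyl]cyclopentyl]hept-5-enoic acid | CCCCCC(=O)/C=C/[C@@H]1[C@@H](C/C=C\CCCC(=O)O)[C@@H](O)C[C@H]1O | target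

**Summary**

Total step count: 12. Longest linear sequence: 12 steps (1 to 20).

**Steps most likely to fail**

Step 3. What may go wrong: erosion of facial control in the first Michael addition, self-condensation of the keto enoate, or a slow or unselective ring closure when both events must run under one set of conditions. Fallback, setting out from 4 and 5 and coming back at 7: the two events would be decoupled. Compound 5 would be turned with Me3SiOTf/Et3N into ethyl (E)-4-(trimethylsilyloxy)penta-2,4-dienoate F1. An iminium-catalysed Mukaiyama–Michael addition of F1 to 4 at −40 °C would use 5-benzyl-2-tert-butyl-3-methylimidazolidin-4-one trifluoroacetate, in the enantiomer that shields the same face (expected to be (2R,5R)). At this temperature the intramolecular step should not set in, so the open-chain keto aldehyde ethyl (2E,6S)-6-[dimethyl(phenyl)silyl]-4,8-dioxooct-2-enoate F2 should be isolable. F2 would then be cyclised in a separate operation with a secondary amine (pyrrolidine/AcOH) under equilibrating conditions, where the silyl-bearing center alone should steer the two new centers into the all-trans cyclopentanone 7.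

Step 10. What may go wrong: β-elimination of silanol from the aldehyde and epimerisation at its α-carbon while it accumulates and is handled, and competing oxidation of the free secondary alcohol. Fallback, setting out from 16 and coming back at 19: a tandem oxidation–Wittig reaction in which the aldehyde is trapped as it forms and no base is present. The neutral stabilised ylide would be made from triphenylphosphine and 1-bromoheptan-2-one through (2-oxoheptyl)triphenylphosphonium bromide F6, which aqueous NaOH would convert into 1-(triphenyl-λ5-phosphanylidene)heptan-2-one F7. Alcohol 16 would then be oxidised with TEMPO/PhI(OAc)2 in CH2Cl2 in the presence of F7, which should give the E-enone 19 directly and bypass both the isolation of 17 and the phosphonate step.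

Step 9. What may go wrong: concurrent loss of the secondary silyl ether, or incomplete cleavage of the primary one, so that the two oxygens are not cleanly told apart. Fallback, setting out from 11 and coming back at 16: the hydroxyls would be distinguished by acylation instead of by selective desilylation. Primary-selective pivaloylation of 11 (PivCl, pyridine, 0 °C) should give [(3aR,4S,5R,6aS)-5-hydroxy-2-oxohexahydro-2H-cyclopenta[b]furan-4-yl]methyl 2,2-dimethylpropanoate F3. Silylation (TBSCl, imidazole) would give [(3aR,4S,5R,6aS)-5-(tert-butyldimethylsilyloxy)-2-oxohexahydro-2H-cyclopenta[b]furan-4-yl]methyl 2,2-dimethylpropanoate F4. Excess i-Bu2AlH at −78 °C would reduce the lactone to the lactol and remove the pivalate in one operation, to give (3aR,4S,5R,6aS)-5-(tert-butyldimethylsilyloxy)-4-(hydroxymethyl)hexahydro-2H-cyclopenta[b]furan-2-ol F5. The Wittig reaction of F5 with the ylide from 14 (one further equivalent for the free hydroxyl) would give 16.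

Further compounds
F1 | step 3 | ethyl (E)-4-(trimethylsilyloxy)penta-2,4-dienoate | C=C(O[Si](C)(C)C)/C=C/C(=O)OCC
F2 | step 3 | ethyl (2E,6S)-6-[dimethyl(phenyl)silyl]-4,8-dioxooct-2-enoate | CCOC(=O)/C=C/C(=O)C[C@@H]([Si](C)(C)c1ccccc1)CC=O
F3 | step 9 | [(3aR,4S,5R,6aS)-5-hydroxy-2-oxohexahydro-2H-cyclopenta[b]furan-4-yl]methyl 2,2-dimethylpropanoate | CC(C)(C)C(=O)OC[C@@H]1[C@@H](CC(=O)O2)[C@@H]2C[C@H]1O
F4 | step 9 | [(3aR,4S,5R,6aS)-5-(tert-butyldimethylsilyloxy)-2-oxohexahydro-2H-cyclopenta[b]furan-4-yl]methyl 2,2-dimethylpropanoate | CC(C)(C)C(=O)OC[C@@H]1[C@@H](CC(=O)O2)[C@@H]2C[C@H]1O[Si](C)(C)C(C)(C)C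
F5 | step 9 | (3aR,4S,5R,6aS)-5-(tert-butyldimethylsilyloxy)-4-(hydroxymethyl)hexahydro-2H-cyclopenta[b]furan-2-ol | OC[C@@H]1[C@@H](CC(O)O2)[C@@H]2C[C@H]1O[Si](C)(C)C(C)(C)C
F6 | step 10 | (2-oxoheptyl)triphenylphosphonium bromide | CCCCCC(=O)C[P+](c1ccccc1)(c1ccccc1)c1ccccc1.[Br-]
F7 | step 10 | 1-(triphenyl-λ5-phosphanylidene)heptan-2-one | CCCCCC(=O)C=P(c1ccccc1)(c1ccccc1)c1ccccc1
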